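**Assumption:** the target SMILES contains no stereocenters, so it is achiral and "single enantiomer" has no consequence. The only unsaturation is the prenyl C=C, which has two methyl groups on one carbon and so has no E/Z isomers. I also assume that MOM-directed lithiation of 3,5-dimethoxyphenol occurs at C2, the position between OMOM and OMe.

## Retrosynthetic overview
1. The target comes from the fully protected flavone by one BCl3 step that cleaves the chelated 5-OMe and the 4'-OMOM together.
2. The pyranone ring is closed last, by base-mediated 6-endo-dig oxa-Michael cyclization of an o-hydroxyaryl ynone. This avoids the chalcone and Baker–Venkataraman routes.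
3. The ynone comes from a lithium aryl-acetylide adding to salicylaldehyde **8**, followed by oxidation of the propargylic alcohol.
4. Aldehyde **8** comes from ortho-formylation of 2-prenyl-3,5-dimethoxyphenol. The prenyl group is placed by MOM-directed ortho-lithiation and Cu-catalysed alkylation of 3,5-dimethoxyphenol.
5. Ring order: the A-ring benzene is built first, then the B-ring alkyne is attached, and the pyranone C-ring is formed last.

## Route

**Step 1**
Reactants: **1** 3,5-dimethoxyphenol; **2** chloromethyl methyl ether (MOMCl)
Product: **3** 1-(methoxymethoxy)-3,5-dimethoxybenzene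
Conditions: NaH, THF/DMF, 0 °C; then MOMCl, 0 °C → rt
Reagents that add atoms: MOMCl, ClCOC
Why: Williamson-type O-alkylation of the phenoxide installs the MOM group, which is needed as a directed-metalation group.

**Step 2**
Reactants: **3**; **4** prenyl bromide (1-bromo-3-methylbut-2-ene)
Product: **5** 2-(methoxymethoxy)-1,5-dimethoxy-3-prenyl… written as 1-MOMO-2-prenyl-3,5-dimethoxybenzene
Conditions: n-BuLi, THF, 0 °C, 1 h; then CuBr·SMe2 (10 mol%), prenyl bromide, −78 °C → rt
Reagents that add atoms: prenyl bromide, CC(C)=CCBr
Why: Directed ortho-metalation occurs at C2, which is flanked by OMOM and OMe; Cu catalysis favours SN2 over SN2′, giving linear prenyl rather than reverse prenyl. This sets the C8-prenyl regiochemistry with no ambiguity.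

**Step 3**
Reactants: **5**
Product: **6** 2-prenyl-3,5-dimethoxyphenol
Conditions: 3 M HCl (aq), THF/MeOH 1:1, rt → 40 °C, monitor closely
Reagents that add atoms: none
Why: Acetal hydrolysis of the aryl MOM ether. Mild conditions are used so the prenyl alkene does not cyclize to a chromane.

**Step 4**
Reactants: **6**; **7** paraformaldehyde
Product: **8** 2-hydroxy-4,6-dimethoxy-3-prenylbenzaldehyde
Conditions: MgCl2, Et3N, (CH2O)n (excess), MeCN, reflux
Reagents that add atoms: paraformaldehyde, C=O
Why: Casnati–Skattebøl Mg-phenoxide ortho-formylation is strictly ortho to OH; the other ortho position is blocked by prenyl and the para position is not activated by this chelation. The aldehyde carbon becomes C4 of the flavone.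

**Step 5**
Reactants: **9** 4-hydroxy-2-methoxybenzaldehyde; **2** MOMCl
Product: **10** 2-methoxy-4-(methoxymethoxy)benzaldehyde
Conditions: iPr2NEt, CH2Cl2, 0 °C → rt
Reagents that add atoms: MOMCl, ClCOC
Why: Phenol protection as the MOM ether, which is stable to base, organolithiums and MnO2.

**Step 6**
Reactants: **10**; **11** Bestmann–Ohira reagent (dimethyl 1-diazo-2-oxopropylphosphonate)
Product: **12** 1-ethynyl-2-methoxy-4-(methoxymethoxy)benzene
Conditions: K2CO3, MeOH, 0 °C → rt
Reagents that add atoms: Bestmann–Ohira reagent, CC(=O)C(=[N+]=[N-])P(=O)(OC)OC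
Why: Seyferth–Gilbert homologation (Ohira–Bestmann variant) converts the aldehyde to the terminal alkyne, and the MOM ether survives the mild base.

**Step 7**
Reactants: **8**; **12**
Product: **13** 1-(2-hydroxy-4,6-dimethoxy-3-prenylphenyl)-3-[2-methoxy-4-(MOMO)phenyl]prop-2-yn-1-ol
Conditions: **12** (2.5 equiv) + n-BuLi (2.5 equiv), THF, −78 °C, 30 min; add **8**, −78 → 0 °C; NH4Cl quench
Reagents that add atoms: none (**12** is the incorporated nucleophile)
Why: 1,2-addition of the lithium acetylide to the aldehyde. The excess acetylide deprotonates the phenol first, so the phenoxide stays intact and the new carbinol carbon is not a stereocenter that matters, because it is oxidized in the next step.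

**Step 8**
Reactants: **13**
Product: **14** 1-(2-hydroxy-4,6-dimethoxy-3-prenylphenyl)-3-[2-methoxy-4-(MOMO)phenyl]prop-2-yn-1-one
Conditions: activated MnO2 (10 equiv), CH2Cl2, rt
Reagents that add atoms: none
Why: MnO2 selectively oxidizes the benzylic/propargylic alcohol to the ynone and leaves the prenyl alkene and MOM ether untouched.

**Step 9**
Reactants: **14**
Product: **15** 5,7-dimethoxy-2-[2-methoxy-4-(MOMO)phenyl]-8-prenyl-4H-chromen-4-one
Conditions: K2CO3 (2 equiv), acetone (or DMF), 60 °C
Reagents that add atoms: none
Why: 6-endo-dig intramolecular oxa-Michael addition of the phenoxide to the ynone β-carbon builds the pyranone ring. Attack at the α-carbon (the 5-exo route to an aurone) is not a Michael-type addition and is disfavoured. This step forms the flavone with no stereocenters.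

**Step 10**
Reactants: **15**
Product: **16** target
Conditions: BCl3 (2.5 equiv), CH2Cl2, −78 → 0 °C, 1 h; then MeOH, NaHCO3 (aq)
Reagents that add atoms: none (B and Cl are not retained; the Me and MOM groups leave as MeCl and MOMCl/MeOH-derived fragments)
Why: BCl3 chelates the C4 carbonyl and the 5-OMe, so demethylation is selective for that group (7-OMe and 2′-OMe are not chelated). The same reagent cleaves the 4′-OMOM, giving the 5-OH/4′-OH target.

## Final checks
- **Target match:** **16** has a flavone core with 5-OH, 7-OMe, 8-prenyl, 2′-OMe and 4′-OH, matching the target SMILES.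
- **A-ring mapping:** aldehyde **8** ring carbons map to the flavone as C1 = C4a, C2-OH = C8a (O1), C3-prenyl = C8, C4-OMe = C7, C5-H = C6, C6-OMe = C5.
- **Stereochemistry:** none is required; the propargylic carbinol stereocenter in **13** is destroyed in Step 8.
- **Atom bookkeeping:** **15** is C25H28O7 and **16** is C22H22O6, a loss of CH2 plus C2H4O (5-Me and MOM), consistent with Step 10.

## Compound list
1 | 3,5-dimethoxyphenol | COc1cc(O)cc(OC)c1 | starting material
2 | chloromethyl methyl ether | ClCOC | starting material (reagent)
3 | 1-(methoxymethoxy)-3,5-dimethoxybenzene | COCOc1cc(OC)cc(OC)c1 | intermediate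
4 | prenyl bromide | CC(C)=CCBr | starting material (reagent)
5 | 1-MOMO-2-prenyl-3,5-dimethoxybenzene | COCOc1c(CC=C(C)C)c(OC)cc(OC)c1 | intermediate
6 | 2-prenyl-3,5-dimethoxyphenol | COc1cc(O)c(CC=C(C)C)c(OC)c1 | intermediate
7 | paraformaldehyde (formaldehyde unit) | C=O | starting material (reagent)
8 | 2-hydroxy-4,6-dimethoxy-3-prenylbenzaldehyde | O=Cc1c(O)c(CC=C(C)C)c(OC)cc1OC | intermediate
9 | 4-hydroxy-2-methoxybenzaldehyde | COc1cc(O)ccc1C=O | starting material
10 | 2-methoxy-4-(methoxymethoxy)benzaldehyde | COCOc1ccc(C=O)c(OC)c1 | intermediate
11 | Bestmann–Ohira reagent | CC(=O)C(=[N+]=[N-])P(=O)(OC)OC | starting material (reagent)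
12 | 1-ethynyl-2-methoxy-4-(methoxymethoxy)benzene | C#Cc1ccc(OCOC)cc1OC | intermediate
13 | propargylic alcohol (racemic, oxidized in Step 8) | COc1cc(OCOC)ccc1C#CC(O)c1c(OC)cc(OC)c(CC=C(C)C)c1O | intermediate
14 | o-hydroxyaryl ynone | COc1cc(OCOC)ccc1C#CC(=O)c1c(OC)cc(OC)c(CC=C(C)C)c1O | intermediate
15 | 5,7-dimethoxy-2-[2-methoxy-4-(MOMO)phenyl]-8-prenylflavone | COc1cc(OCOC)ccc1-c1cc(=O)c2c(OC)cc(OC)c(CC=C(C)C)c2o1 | intermediate
16 | target (achiral) | COc1cc(O)ccc1-c1cc(=O)c2c(O)cc(OC)c(CC=C(C)C)c2o1 | target

## Totals
- Total steps: 10.
- Longest linear sequence: 8 steps (1 → 3 → 5 → 6 → 8 → 13 → 14 → 15 → 16, counting Steps 1, 2, 3, 4, 7, 8, 9, 10).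

## Three steps most likely to fail
1. **Step 2 (ortho-lithiation/prenylation).** Lithiation could go partly to C4, or SN2′ coupling could give reverse prenyl.
   - Fallback: drop the A-ring prenylation. Start from commercial 2-hydroxy-4,6-dimethoxybenzaldehyde, run the same ynone/cyclization sequence to the 8-unsubstituted flavone, then install C8 late by regioselective 8-bromination (NBS) and Negishi or Kumada coupling with prenylzinc or prenylmagnesium chloride.
2. **Step 9 (6-endo-dig cyclization).** Intermolecular conjugate addition, oligomerization or 5-exo aurone formation could compete.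
   - Fallback: convert the ynone to the 1,3-diketone by Au(I)-catalysed hydration, then close the ring by acid-catalysed cyclodehydration. This changes the mechanism from a Michael-type ring closure to diketone cyclodehydration.
3. **Step 10 (BCl3 selective demethylation).** Over-cleavage of 7-OMe or 2′-OMe, or acid attack on the prenyl alkene, could occur.
   - Fallback: carry the C5 oxygen as a MOM ether from the start (from 5-methoxyresorcinol, mono-MOM protected), so that every protecting group is removed in the last step by mild PPTS or dilute HCl/MeOH, and no selective methyl-ether cleavage is needed.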